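**Strategy.** The dihydropyran ring of chroman ring A is cut across O1–C8a and C2–C3: O1 and C2 are the carbonyl group of a methyl ketone, and C3–C4–C4a–C8a is a 2-arylethyl unit that is nucleophilic at C3 (alkylzinc) and electrophilic at C8a (aryl bromide para to O6). In one flask, ligand-controlled asymmetric alkyl transfer to ketone 6 and palladium-catalysed C–O coupling of the resulting tertiary alkoxide close the ring and set C2 (S). The precursor is a 5,5'-linked biaryl that already carries the (2R)-chroman ring B, built the same way with the enantiomeric ligand from a symmetric biaryl; wrong-face addition in either annulation surfaces only as the separable homochiral diastereomer.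

Key step: step 14

Remark on the chemistry: the target SMILES leaves the configuration of the 5,5' biaryl axis open, so no axial control is attempted; compounds 13–31 are carried as atropisomer mixtures and drawn without axial descriptors (for the (2S,2'R) product the two axial forms are mirror images). The chain termini of the target are read as (2Z)-2-methyl-2-enoic acids.

Abbreviations: Re-L* and Si-L* are the two enantiomers of trans-1,2-bis(2-hydroxycamphor-10-sulfonamido)cyclohexane, named after the face of a methyl ketone (O > CH2R > CH3) to which each should direct alkyl transfer, to be assigned beforehand on 4-phenylbutan-2-one; TEEDA is N,N,N',N'-tetraethylethylenediamine (binds LiI).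

**Step 1**
Reactants: 1 (E)-geranylacetone
Product: 3 (5E)-9,10-epoxy-6,10-dimethylundec-5-en-2-one, via bromohydrin 2 (not isolated)
Conditions: NBS, THF/H2O, 0 °C; then K2CO3, MeOH, rt
Reagents that add atoms: water, O
Why: Bromonium formation in aqueous THF should favour the terminal trisubstituted alkene of the chain and base closes the bromohydrin to the epoxide (bromohydrin/epoxide formation); the epoxide stereocenter is removed in step 2 and is left undefined.

**Step 2**
Reactants: 3 (5E)-9,10-epoxy-6,10-dimethylundec-5-en-2-one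
Product: 5 (4E)-4-methyl-8-oxonon-4-enal, via glycol 4 (not isolated)
Conditions: HIO4·2H2O, THF/H2O, 0 °C to rt
Reagents that add atoms: none
Why: Periodic acid opens the epoxide with water at the tertiary carbon and cleaves the glycol (Malaprade cleavage), excising acetone and leaving the aldehyde while the ketone and the E alkene are untouched.

**Step 3**
Reactants: 5 (4E)-4-methyl-8-oxonon-4-enal
Product: 6 ethyl (2Z,6E)-2,6-dimethyl-10-oxoundeca-2,6-dienoate
Conditions: ethyl 2-[bis(2,2,2-trifluoroethoxy)phosphoryl]propanoate, KN(SiMe3)2, 18-crown-6, THF, −78 °C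
Reagents that add atoms: ethyl 2-[bis(2,2,2-trifluoroethoxy)phosphoryl]propanoate, CCOC(=O)C(C)P(=O)(OCC(F)(F)F)OCC(F)(F)F
Why: Still–Gennari olefination: the preformed electron-poor phosphonate anion adds to the aldehyde rather than the ketone at −78 °C and eliminates under kinetic control to the Z trisubstituted enoate.

**Step 4**
Reactants: 7 3-hydroxy-5-methylbenzaldehyde
Product: 8 3-(methoxymethoxy)-5-methylbenzaldehyde
Conditions: MOMCl, iPr2NEt, CH2Cl2, 0 °C to rt
Reagents that add atoms: chloromethyl methyl ether, COCCl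
Why: Standard O-alkylation of the phenol; the MOM ether later serves as ortho-director in step 5 and as para-activator in step 7.

**Step 5**
Reactants: 8 3-(methoxymethoxy)-5-methylbenzaldehyde
Product: 12 2-iodo-3-(methoxymethoxy)-5-methylbenzaldehyde, via lithium α-amino alkoxide 9 (not isolated), via aryllithium 10 (not isolated), via iodo α-amino alkoxide 11 (not isolated)
Conditions: LiN(Me)CH2CH2NMe2, THF, −20 °C; n-BuLi, −20 °C; I2, −78 °C to rt; aq. NH4Cl
Reagents that add atoms: iodine, II
Why: Directed ortho-lithiation: the in situ α-amino alkoxide masks the aldehyde and cooperates with the MOM ether so that n-BuLi should deprotonate the carbon between the two groups, iodine traps the aryllithium and work-up releases the aldehyde.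

**Step 6**
Reactants: 12 2-iodo-3-(methoxymethoxy)-5-methylbenzaldehyde (two molecules, homocoupling)
Product: 13 6,6'-bis(methoxymethoxy)-4,4'-dimethylbiphenyl-2,2'-dicarbaldehyde
Conditions: activated copper powder, DMF, 130 °C
Reagents that add atoms: 2-iodo-3-(methoxymethoxy)-5-methylbenzaldehyde (the second molecule of 12), O=Cc1cc(C)cc(OCOC)c1I
Why: Ullmann homocoupling: two molecules of aryl iodide 12 are joined at their iodine-bearing carbons, each losing iodide to copper; the ortho formyl group favours the coupling, which should form the tetra-ortho-substituted 5,5' biaryl bond as a racemic axis.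

**Step 7**
Reactants: 13 6,6'-bis(methoxymethoxy)-4,4'-dimethylbiphenyl-2,2'-dicarbaldehyde
Product: 14 3,3'-dibromo-6,6'-bis(methoxymethoxy)-4,4'-dimethylbiphenyl-2,2'-dicarbaldehyde
Conditions: NBS (2.2 equiv), MeCN, rt
Reagents that add atoms: N-bromosuccinimide, O=C1CCC(=O)N1Br
Why: Electrophilic aromatic bromination para to each MOM ether and ortho to the formyl group, the pattern known for 3-alkoxybenzaldehydes, places the leaving group on the future C8a and C8a' before any alkene is present.

**Step 8**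
Reactants: 14 3,3'-dibromo-6,6'-bis(methoxymethoxy)-4,4'-dimethylbiphenyl-2,2'-dicarbaldehyde
Product: 15 3,3'-dibromo-6,6'-bis(methoxymethoxy)-4,4'-dimethyl-2,2'-divinylbiphenyl
Conditions: Ph3PCH3Br, KOtBu, THF, 0 °C to rt
Reagents that add atoms: methyltriphenylphosphonium bromide, C[P+](c1ccccc1)(c1ccccc1)c1ccccc1.[Br-]
Why: Wittig methylenation of both aldehydes installs C3 and C3' as the terminal carbons of two vinyl groups.

**Step 9**
Reactants: 15 3,3'-dibromo-6,6'-bis(methoxymethoxy)-4,4'-dimethyl-2,2'-divinylbiphenyl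
Product: 17 2-[3,3'-dibromo-6,6'-bis(methoxymethoxy)-4,4'-dimethyl-2'-vinylbiphenyl-2-yl]ethanol, via alkylborane 16 (not isolated)
Conditions: 9-BBN (1.0 equiv), THF, 0 °C to rt; then H2O2, aq. NaOAc
Reagents that add atoms: hydrogen peroxide, OO
Why: Anti-Markovnikov hydroboration–oxidation of one of the two equivalent vinyl groups; the desymmetrisation is statistical, so the mono-alcohol is separated and unreacted 15 is recycled.

**Step 10**
Reactants: 17 2-[3,3'-dibromo-6,6'-bis(methoxymethoxy)-4,4'-dimethyl-2'-vinylbiphenyl-2-yl]ethanol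
Product: 18 3,3'-dibromo-2-(2-iodoethyl)-6,6'-bis(methoxymethoxy)-4,4'-dimethyl-2'-vinylbiphenyl
Conditions: PPh3, I2, imidazole, CH2Cl2, 0 °C
Reagents that add atoms: iodine, II
Why: Appel reaction converts the primary alcohol into the iodide without touching the vinyl group, the MOM ethers or the aryl bromides.

**Step 11**
Reactants: 18 3,3'-dibromo-2-(2-iodoethyl)-6,6'-bis(methoxymethoxy)-4,4'-dimethyl-2'-vinylbiphenyl; 6 ethyl (2Z,6E)-2,6-dimethyl-10-oxoundeca-2,6-dienoate
Product: 22 ethyl (2Z,6E)-9-[(2R)-5-(3-bromo-6-(methoxymethoxy)-4-methyl-2-vinylphenyl)-6-(methoxymethoxy)-2,8-dimethylchroman-2-yl]-2,6-dimethylnona-2,6-dienoate, via alkylzinc iodide 19 (not isolated), via mixed alkylzinc 20 (not isolated), via tertiary alkoxide 21 (not isolated)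
Conditions: Zn dust, THF, 40 °C; Me3SiCH2Li, −78 °C; then 6, Ti(OiPr)4, Si-L* (10 mol %), TEEDA, toluene, rt; then tBuOH, evaporate; Pd(OAc)2, 2-(di-tert-butylphosphino)-1,1'-binaphthyl, Cs2CO3, toluene, 80 °C
Reagents that add atoms: none
Why: The same one-flask sequence as in step 14 is run with the other ligand enantiomer: zinc insertion and silylmethyl exchange give 20, titanium-catalysed asymmetric alkyl transfer to the Si face of ketone 6 sets C2' (R) under ligand control, and Buchwald–Hartwig-type etherification of alkoxide 21 at the adjacent C–Br bond closes the pyran ring of ring B, while the second aryl bromide, which has no tethered nucleophile, and the hindered vinyl group are expected to survive.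

**Step 12**
Reactants: 22 ethyl (2Z,6E)-9-[(2R)-5-(3-bromo-6-(methoxymethoxy)-4-methyl-2-vinylphenyl)-6-(methoxymethoxy)-2,8-dimethylchroman-2-yl]-2,6-dimethylnona-2,6-dienoate
Product: 24 ethyl (2Z,6E)-9-[(2R)-5-(3-bromo-2-(2-hydroxyethyl)-6-(methoxymethoxy)-4-methylphenyl)-6-(methoxymethoxy)-2,8-dimethylchroman-2-yl]-2,6-dimethylnona-2,6-dienoate, via alkylborane 23 (not isolated)
Conditions: 9-BBN (1.2 equiv), THF, 0 °C to rt; then H2O2, aq. NaOAc
Reagents that add atoms: hydrogen peroxide, OO
Why: Hydroboration–oxidation in which 9-BBN should select the monosubstituted vinyl group over the two trisubstituted alkenes and the enoate, and buffered oxidation keeps the ethyl ester.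

**Step 13**
Reactants: 24 ethyl (2Z,6E)-9-[(2R)-5-(3-bromo-2-(2-hydroxyethyl)-6-(methoxymethoxy)-4-methylphenyl)-6-(methoxymethoxy)-2,8-dimethylchroman-2-yl]-2,6-dimethylnona-2,6-dienoate
Product: 25 ethyl (2Z,6E)-9-[(2R)-5-(3-bromo-2-(2-iodoethyl)-6-(methoxymethoxy)-4-methylphenyl)-6-(methoxymethoxy)-2,8-dimethylchroman-2-yl]-2,6-dimethylnona-2,6-dienoate
Conditions: PPh3, I2, imidazole, CH2Cl2, 0 °C
Reagents that add atoms: iodine, II
Why: Appel reaction with the preformed phosphine–iodine complex gives the primary iodide and leaves the trisubstituted alkenes, the Z-enoate and the chroman untouched.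

**Step 14**
Reactants: 25 ethyl (2Z,6E)-9-[(2R)-5-(3-bromo-2-(2-iodoethyl)-6-(methoxymethoxy)-4-methylphenyl)-6-(methoxymethoxy)-2,8-dimethylchroman-2-yl]-2,6-dimethylnona-2,6-dienoate; 6 ethyl (2Z,6E)-2,6-dimethyl-10-oxoundeca-2,6-dienoate
Product: 29 diethyl (2Z,2'Z,6E,6'E)-9,9'-[(2S,2'R)-6,6'-bis(methoxymethoxy)-2,2',8,8'-tetramethyl-5,5'-bichroman-2,2'-diyl]bis(2,6-dimethylnona-2,6-dienoate), via alkylzinc iodide 26 (not isolated), via mixed alkylzinc 27 (not isolated), via tertiary alkoxide 28 (not isolated)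
Conditions: Zn dust, THF, 40 °C; Me3SiCH2Li, −78 °C; then 6 (1.3 equiv), Ti(OiPr)4, Re-L* (10 mol %), TEEDA, toluene, rt; then tBuOH, evaporate; Pd(OAc)2, 2-(di-tert-butylphosphino)-1,1'-binaphthyl, Cs2CO3, toluene, 80 °C
Reagents that add atoms: none
Why: Zinc inserts into the primary C–I bond of 25 and exchange with Me3SiCH2Li gives the mixed alkylzinc 27 (non-transferable silylmethyl group), whose C3 is passed via an alkyltitanium species inside the chiral titanium bis(sulfonamide) diolate to the Re face of the methyl ketone of 6, forming C2–C3 and the tertiary alkoxide 28; after alkoxide exchange with tBuOH, zerovalent palladium inserts into the C8a–Br bond, the tertiary alkoxide replaces bromide on palladium and C–O reductive elimination forms O1–C8a. The closest known reaction types are the titanium-catalysed asymmetric addition of functionalised dialkylzincs to ketones and the Buchwald–Hartwig-type intramolecular etherification of tertiary alcohols with aryl bromides, run here consecutively in one flask. The only ring closed is the dihydropyran of chroman ring A, a six-membered closure by C(sp2)–O reductive elimination from a seven-membered oxapalladacycle. The new stereocenter C2 (S) is set by the ligand enantiomer (reagent control, methyl against the homoallylic chain), and both atropisomers of 25 lead to the same (2S,2'R) diastereomer because its two axial forms are mirror images. The step needs chemoselectivity for the ketone over the two enoates, which the weakly basic zinc/titanium reagent should secure, and face selectivity at a dialkyl ketone, which is only moderate in precedent; a wrong-face addition gives the homochiral (2R,2'R) diastereomer, which is removed by chromatography. The C8a–Br bond is the only site for oxidative addition and Cs2CO3 should not deprotonate the Z-enoates.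

**Step 15**
Reactants: 29 diethyl (2Z,2'Z,6E,6'E)-9,9'-[(2S,2'R)-6,6'-bis(methoxymethoxy)-2,2',8,8'-tetramethyl-5,5'-bichroman-2,2'-diyl]bis(2,6-dimethylnona-2,6-dienoate)
Product: 30 diethyl (2Z,2'Z,6E,6'E)-9,9'-[(2S,2'R)-6,6'-dihydroxy-2,2',8,8'-tetramethyl-5,5'-bichroman-2,2'-diyl]bis(2,6-dimethylnona-2,6-dienoate)
Conditions: HCl, EtOH, 40 °C
Reagents that add atoms: none
Why: Acid-catalysed acetal exchange removes both MOM ethers, with ethanol matching the ethyl esters and trapping formaldehyde as diethoxymethane.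

**Step 16**
Reactants: 30 diethyl (2Z,2'Z,6E,6'E)-9,9'-[(2S,2'R)-6,6'-dihydroxy-2,2',8,8'-tetramethyl-5,5'-bichroman-2,2'-diyl]bis(2,6-dimethylnona-2,6-dienoate)
Product: 31 (2Z,2'Z,6E,6'E)-9,9'-[(2S,2'R)-6,6'-dihydroxy-2,2',8,8'-tetramethyl-5,5'-bichroman-2,2'-diyl]bis(2,6-dimethylnona-2,6-dienoic acid) (target CNP0282703.1)
Conditions: LiOH·H2O, THF/EtOH/H2O, 40 °C, argon; then dilute HCl
Reagents that add atoms: lithium hydroxide, [Li+].[OH-]
Why: Saponification of both hindered Z-enoates (acyl–oxygen cleavage by hydroxide) under argon at mild temperature, chosen to limit Z to E isomerisation and oxidation of the free chromanols, followed by acidification to the diacid.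

**Compound list**

1 | (E)-geranylacetone, (5E)-6,10-dimethylundeca-5,9-dien-2-one | CC(=O)CC/C=C(C)/CCC=C(C)C | starting material
2 | (5E)-9-bromo-10-hydroxy-6,10-dimethylundec-5-en-2-one | CC(=O)CC/C=C(C)/CCC(Br)C(C)(C)O | intermediate (not isolated)
3 | (5E)-9,10-epoxy-6,10-dimethylundec-5-en-2-one | CC(=O)CC/C=C(C)/CCC1OC1(C)C | intermediate
4 | (5E)-9,10-dihydroxy-6,10-dimethylundec-5-en-2-one | CC(=O)CC/C=C(C)/CCC(O)C(C)(C)O | intermediate (not isolated)
5 | (4E)-4-methyl-8-oxonon-4-enal | CC(=O)CC/C=C(C)/CCC=O | intermediate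
6 | ethyl (2Z,6E)-2,6-dimethyl-10-oxoundeca-2,6-dienoate | CCOC(=O)/C(C)=C\CC/C(C)=C/CCC(C)=O | intermediate
7 | 3-hydroxy-5-methylbenzaldehyde | O=Cc1cc(C)cc(O)c1 | starting material
8 | 3-(methoxymethoxy)-5-methylbenzaldehyde | O=Cc1cc(C)cc(OCOC)c1 | intermediate
9 | lithium α-amino alkoxide of 8 | [Li]OC(N(C)CCN(C)C)c1cc(C)cc(OCOC)c1 | intermediate (not isolated)
10 | 2-lithio derivative of 9 | [Li]OC(N(C)CCN(C)C)c1cc(C)cc(OCOC)c1[Li] | intermediate (not isolated)
11 | 2-iodo derivative of 9 | [Li]OC(N(C)CCN(C)C)c1cc(C)cc(OCOC)c1I | intermediate (not isolated)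
12 | 2-iodo-3-(methoxymethoxy)-5-methylbenzaldehyde | O=Cc1cc(C)cc(OCOC)c1I | intermediate
13 | 6,6'-bis(methoxymethoxy)-4,4'-dimethylbiphenyl-2,2'-dicarbaldehyde | O=Cc1cc(C)cc(OCOC)c1-c1c(OCOC)cc(C)cc1C=O | intermediate
14 | 3,3'-dibromo-6,6'-bis(methoxymethoxy)-4,4'-dimethylbiphenyl-2,2'-dicarbaldehyde | O=Cc1c(Br)c(C)cc(OCOC)c1-c1c(OCOC)cc(C)c(Br)c1C=O | intermediate
15 | 3,3'-dibromo-6,6'-bis(methoxymethoxy)-4,4'-dimethyl-2,2'-divinylbiphenyl | C=Cc1c(Br)c(C)cc(OCOC)c1-c1c(OCOC)cc(C)c(Br)c1C=C | intermediate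
16 | B-(2-arylethyl)-9-borabicyclo[3.3.1]nonane from 15 | C=Cc1c(Br)c(C)cc(OCOC)c1-c1c(OCOC)cc(C)c(Br)c1CCB1C2CCCC1CCC2 | intermediate (not isolated)
17 | 2-[3,3'-dibromo-6,6'-bis(methoxymethoxy)-4,4'-dimethyl-2'-vinylbiphenyl-2-yl]ethanol | C=Cc1c(Br)c(C)cc(OCOC)c1-c1c(OCOC)cc(C)c(Br)c1CCO | intermediate
18 | 3,3'-dibromo-2-(2-iodoethyl)-6,6'-bis(methoxymethoxy)-4,4'-dimethyl-2'-vinylbiphenyl | C=Cc1c(Br)c(C)cc(OCOC)c1-c1c(OCOC)cc(C)c(Br)c1CCI | intermediate
19 | alkylzinc iodide from 18 | C=Cc1c(Br)c(C)cc(OCOC)c1-c1c(OCOC)cc(C)c(Br)c1CC[Zn]I | intermediate (not isolated)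
20 | alkyl(trimethylsilylmethyl)zinc from 19 | C=Cc1c(Br)c(C)cc(OCOC)c1-c1c(OCOC)cc(C)c(Br)c1CC[Zn]C[Si](C)(C)C | intermediate (not isolated)
21 | ethyl (2Z,6E,10R)-12-[3,3'-dibromo-6,6'-bis(methoxymethoxy)-4,4'-dimethyl-2'-vinylbiphenyl-2-yl]-10-hydroxy-2,6,10-trimethyldodeca-2,6-dienoate (formed as its metal alkoxide, drawn as the alcohol) | C=Cc1c(Br)c(C)cc(OCOC)c1-c1c(OCOC)cc(C)c(Br)c1CC[C@@](C)(CC/C=C(\C)CC/C=C(/C)C(=O)OCC)O | intermediate (not isolated)
22 | ethyl (2Z,6E)-9-[(2R)-5-(3-bromo-6-(methoxymethoxy)-4-methyl-2-vinylphenyl)-6-(methoxymethoxy)-2,8-dimethylchroman-2-yl]-2,6-dimethylnona-2,6-dienoate | C=Cc1c(Br)c(C)cc(OCOC)c1-c1c(OCOC)cc(C)c2c1CC[C@@](C)(CC/C=C(\C)CC/C=C(/C)C(=O)OCC)O2 | intermediate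
23 | B-(2-arylethyl)-9-borabicyclo[3.3.1]nonane from 22 | C1CCC2CCCC1B2CCc1c(Br)c(C)cc(OCOC)c1-c1c(OCOC)cc(C)c2c1CC[C@@](C)(CC/C=C(\C)CC/C=C(/C)C(=O)OCC)O2 | intermediate (not isolated)
24 | ethyl (2Z,6E)-9-[(2R)-5-(3-bromo-2-(2-hydroxyethyl)-6-(methoxymethoxy)-4-methylphenyl)-6-(methoxymethoxy)-2,8-dimethylchroman-2-yl]-2,6-dimethylnona-2,6-dienoate | OCCc1c(Br)c(C)cc(OCOC)c1-c1c(OCOC)cc(C)c2c1CC[C@@](C)(CC/C=C(\C)CC/C=C(/C)C(=O)OCC)O2 | intermediate
25 | ethyl (2Z,6E)-9-[(2R)-5-(3-bromo-2-(2-iodoethyl)-6-(methoxymethoxy)-4-methylphenyl)-6-(methoxymethoxy)-2,8-dimethylchroman-2-yl]-2,6-dimethylnona-2,6-dienoate | ICCc1c(Br)c(C)cc(OCOC)c1-c1c(OCOC)cc(C)c2c1CC[C@@](C)(CC/C=C(\C)CC/C=C(/C)C(=O)OCC)O2 | intermediate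
26 | alkylzinc iodide from 25 | I[Zn]CCc1c(Br)c(C)cc(OCOC)c1-c1c(OCOC)cc(C)c2c1CC[C@@](C)(CC/C=C(\C)CC/C=C(/C)C(=O)OCC)O2 | intermediate (not isolated)
27 | alkyl(trimethylsilylmethyl)zinc from 26 | C[Si](C)(C)C[Zn]CCc1c(Br)c(C)cc(OCOC)c1-c1c(OCOC)cc(C)c2c1CC[C@@](C)(CC/C=C(\C)CC/C=C(/C)C(=O)OCC)O2 | intermediate (not isolated)
28 | (10S)-tertiary alcohol of the ring A arm, ring B chroman (2R) (formed as its metal alkoxide, drawn as the alcohol) | CCOC(=O)/C(C)=C\CC/C(C)=C/CC[C@@](O)(C)CCc1c(Br)c(C)cc(OCOC)c1-c1c(OCOC)cc(C)c2c1CC[C@@](C)(CC/C=C(\C)CC/C=C(/C)C(=O)OCC)O2 | intermediate (not isolated)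
29 | diethyl (2Z,2'Z,6E,6'E)-9,9'-[(2S,2'R)-6,6'-bis(methoxymethoxy)-2,2',8,8'-tetramethyl-5,5'-bichroman-2,2'-diyl]bis(2,6-dimethylnona-2,6-dienoate) | CCOC(=O)/C(C)=C\CC/C(C)=C/CC[C@@]1(C)CCc2c(c(C)cc(OCOC)c2-c2c(OCOC)cc(C)c3c2CC[C@@](C)(CC/C=C(\C)CC/C=C(/C)C(=O)OCC)O3)O1 | intermediate
30 | diethyl (2Z,2'Z,6E,6'E)-9,9'-[(2S,2'R)-6,6'-dihydroxy-2,2',8,8'-tetramethyl-5,5'-bichroman-2,2'-diyl]bis(2,6-dimethylnona-2,6-dienoate) | CCOC(=O)/C(C)=C\CC/C(C)=C/CC[C@@]1(C)CCc2c(c(C)cc(O)c2-c2c(O)cc(C)c3c2CC[C@@](C)(CC/C=C(\C)CC/C=C(/C)C(=O)OCC)O3)O1 | intermediate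
31 | (2Z,2'Z,6E,6'E)-9,9'-[(2S,2'R)-6,6'-dihydroxy-2,2',8,8'-tetramethyl-5,5'-bichroman-2,2'-diyl]bis(2,6-dimethylnona-2,6-dienoic acid) | C/C(=C/CC/C(C)=C/CC[C@@]1(C)CCc2c(c(C)cc(O)c2-c2c(O)cc(C)c3c2CC[C@@](C)(CC/C=C(\C)CC/C=C(/C)C(=O)O)O3)O1)C(=O)O | target

**Step count and risks**

Total step count: 16 (steps 1–3 give ketone 6, which is used in steps 11 and 14; steps 4–16 run from 7 to 31). Longest linear sequence: 13 steps (steps 4–16).

Steps most likely to fail:

1. Step 14 (key step). The alkyl transfer from the hindered mixed zinc reagent may be incomplete, the face selectivity at the dialkyl ketone may be low, or the bromide may be lost reductively in the palladium stage in the presence of residual alkoxides. Fallback, in two isolated operations by known chemistry: from 25, zinc insertion gives the alkylzinc iodide 26, whose MgCl2-promoted addition to 6 without chiral ligand gives the tertiary alcohol as both C2 epimers F1, which is isolated. Buchwald–Hartwig-type cyclisation (Pd(OAc)2, 2-(di-tert-butylphosphino)-1,1'-binaphthyl, Cs2CO3, toluene) then gives 29 together with its (2R,2'R) diastereomer F2, which is removed by preparative HPLC. The route is rejoined at 29.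

2. Step 11. The same failure processes apply, and in addition the second aryl bromide or the vinyl group may be consumed during the palladium stage. Fallback: from 18, zinc insertion to 19 and MgCl2-promoted addition to 6 give the isolated tertiary alcohol as both C2' epimers F3, which is cyclised under the same palladium conditions at lower catalyst loading to 22 and its (2'S) epimer F4. F4 is removed on a chiral stationary phase (or carried on, since after step 14 the error appears only as the homochiral diastereomer). The route is rejoined at 22.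

3. Step 16. The hindered Z-enoates may isomerise to the E acids during prolonged basic hydrolysis, and the free chromanols may oxidise in the basic medium. Fallback with reversed order and neutral hydrolysis: from 29, Me3SnOH in 1,2-dichloroethane at 80 °C cleaves both ethyl esters while the phenols are still protected and gives the bis-MOM diacid F5. The MOM groups are then removed with ZnBr2 and propane-1-thiol in CH2Cl2, rejoining the route at 31.

**Further compounds**

F1 | step 14 | tertiary alcohol of the ring A arm as both C2 epimers, ring B chroman (2R) | CCOC(=O)/C(C)=C\CC/C(C)=C/CCC(O)(C)CCc1c(Br)c(C)cc(OCOC)c1-c1c(OCOC)cc(C)c2c1CC[C@@](C)(CC/C=C(\C)CC/C=C(/C)C(=O)OCC)O2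
F2 | step 14 | (2R,2'R) diastereomer of 29 | CCOC(=O)/C(C)=C\CC/C(C)=C/CC[C@]1(C)CCc2c(c(C)cc(OCOC)c2-c2c(OCOC)cc(C)c3c2CC[C@@](C)(CC/C=C(\C)CC/C=C(/C)C(=O)OCC)O3)O1
F3 | step 11 | tertiary alcohol corresponding to 21 as both C2' epimers | C=Cc1c(Br)c(C)cc(OCOC)c1-c1c(OCOC)cc(C)c(Br)c1CCC(C)(O)CC/C=C(\C)CC/C=C(/C)C(=O)OCC
F4 | step 11 | (2'S) epimer of 22 | C=Cc1c(Br)c(C)cc(OCOC)c1-c1c(OCOC)cc(C)c2c1CC[C@](C)(CC/C=C(\C)CC/C=C(/C)C(=O)OCC)O2
F5 | step 16 | (2Z,2'Z,6E,6'E)-9,9'-[(2S,2'R)-6,6'-bis(methoxymethoxy)-2,2',8,8'-tetramethyl-5,5'-bichroman-2,2'-diyl]bis(2,6-dimethylnona-2,6-dienoic acid) | C/C(=C/CC/C(C)=C/CC[C@@]1(C)CCc2c(c(C)cc(OCOC)c2-c2c(OCOC)cc(C)c3c2CC[C@@](C)(CC/C=C(\C)CC/C=C(/C)C(=O)O)O3)O1)C(=O)O
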